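**Retrosynthetic overview**
- Last operation: hydrogenolysis of two O-benzyl groups (no ring formed).
- Key disconnection: C4–C4a (intramolecular Friedel–Crafts acylation, ring C) and pyranone O1–C2 (enol lactonisation of a tert-butyl 3,5-dioxo ester) are cut together, so both rings close in one flask from an open-chain acid.
- ArCH2–C bond: reductive Knoevenagel union of an aryl aldehyde with the dioxo ester; the aldehyde carbon becomes the CH2 bridge.
- C2–O1 bond: Mitsunobu etherification (inversion) of the single free, CHO-chelated OH of di-O-benzyl phloroglucinaldehyde with an (R)-β-hydroxy ester. This sets (2S) and, because the ether sits next to the formyl carbon, fixes the bridge at C8 by construction.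
- Ring order: ring A and the phenyl ring are bought; ring C and the pyranone form together in step 5; no ring is made afterwards.

Assumption: 3,5-dioxo esters and acids are drawn as keto tautomers and their enolisable CH centres are left undefined, since both become sp2 in the pyranone.

**Step 1**
Reactants: 1 2,4,6-trihydroxybenzaldehyde
Product: 2 2,4-bis(benzyloxy)-6-hydroxybenzaldehyde
Conditions: BnBr (2.05 equiv), K2CO3 (2.2 equiv), DMF, 0 °C → rt
Reagents that add atoms: benzyl bromide BrCc1ccccc1
Why: Williamson O-benzylation takes the 4-OH and one ortho OH, while the last OH stays free because it is held in the CHO···HO hydrogen bond, which leaves exactly one phenol, next to the formyl carbon.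

**Step 2**
Reactants: 2 2,4-bis(benzyloxy)-6-hydroxybenzaldehyde; 3 ethyl (3R)-3-hydroxy-3-phenylpropanoate
Product: 5 (3S)-3-[3,5-bis(benzyloxy)-2-formylphenoxy]-3-phenylpropanoic acid, via ethyl ester 4 (not isolated)
Conditions: PPh3, DIAD, THF, 0 °C → rt; then LiOH·H2O, THF–H2O, 0 °C; 1 M HCl
Reagents that add atoms: lithium hydroxide [Li+].[OH-]
Why: Mitsunobu etherification proceeds by SN2 inversion at the benzylic carbinol, turning the (R)-alcohol into the (S)-aryl ether that becomes C2 of the flavanone, and saponification in the same flask (hydroxide attacks the ester carbonyl far faster than it removes the α-proton) lets the acid be extracted away from Ph3PO.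

**Step 3**
Reactants: 6 tert-butyl 3-oxopentanoate; 7 N-methoxy-N-methylpropanamide
Product: 8 tert-butyl 4-methyl-3,5-dioxoheptanoate
Conditions: LDA (2.2 equiv), THF, 0 °C; then 7, −78 → 0 °C; 1 M HCl
Reagents that add atoms: none
Why: Huckin–Weiler dianion γ-acylation, in which the more reactive γ-carbanion attacks the Weinreb amide and the chelated tetrahedral adduct releases the 1,3-diketone only on work-up.

**Step 4**
Reactants: 5 (3S)-3-[3,5-bis(benzyloxy)-2-formylphenoxy]-3-phenylpropanoic acid; 8 tert-butyl 4-methyl-3,5-dioxoheptanoate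
Product: 10 (3S)-3-{3,5-bis(benzyloxy)-2-[2-(tert-butoxycarbonyl)-4-methyl-3,5-dioxoheptyl]phenoxy}-3-phenylpropanoic acid, via arylidene dioxo ester 9 (not isolated)
Conditions: L-proline (20 mol %), Hantzsch ester (1.2 equiv), EtOH, 50 °C
Reagents that add atoms: none
Why: Three-component reductive alkylation, in which Knoevenagel condensation can occur only at C2 of 8 (the sole CH2 between two carbonyls) and the arylidene is reduced in situ by hydride transfer from the Hantzsch ester; the new chain stereocentres are irrelevant and C3 of the acid is untouched.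

**Step 5**
Reactants: 10 (3S)-3-{3,5-bis(benzyloxy)-2-[2-(tert-butoxycarbonyl)-4-methyl-3,5-dioxoheptyl]phenoxy}-3-phenylpropanoic acid
Product: 13 (2S)-5,7-bis(benzyloxy)-8-[(6-ethyl-4-hydroxy-5-methyl-2-oxo-2H-pyran-3-yl)methyl]-2-phenylchroman-4-one, via chromanone tert-butyl ester 11 (not isolated), via chromanone dioxo acid 12 (not isolated)
Conditions: TFAA (5 equiv), TFA–CH2Cl2 (1:1), 0.02 M, 0 °C → rt; then aq. NaHCO3
Reagents that add atoms: none
Why: The mixed trifluoroacetic anhydride of the acid acylates the only free position ortho to the ether oxygen (intramolecular Friedel–Crafts acylation, ring C, stereocentre not involved), while TFA cleaves the tert-butyl ester and TFAA dehydrates the 3,5-dioxo acid through its C5 enol to the 4-hydroxy-2-pyranone (standard TFA/TFAA pyrone closure); each closure is routine under these conditions and only their combination in one flask is untested.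

**Step 6**
Reactants: 13 (2S)-5,7-bis(benzyloxy)-8-[(6-ethyl-4-hydroxy-5-methyl-2-oxo-2H-pyran-3-yl)methyl]-2-phenylchroman-4-one
Product: 14 (2S)-8-[(6-ethyl-4-hydroxy-5-methyl-2-oxo-2H-pyran-3-yl)methyl]-5,7-dihydroxy-2-phenylchroman-4-one
Conditions: H2 (1 atm), 10% Pd/C, EtOAc, rt, stopped at full conversion
Reagents that add atoms: none
Why: Hydrogenolysis of the two aryl benzyl ethers under neutral conditions is faster than reduction of the ring C2–O bond, the ketone or the pyranone, and no base is present that could open ring C, so C2 stays (S).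

**Compound list**
1 | 2,4,6-trihydroxybenzaldehyde | O=Cc1c(O)cc(O)cc1O | starting material
2 | 2,4-bis(benzyloxy)-6-hydroxybenzaldehyde | O=Cc1c(O)cc(OCc2ccccc2)cc1OCc1ccccc1 | intermediate
3 | ethyl (3R)-3-hydroxy-3-phenylpropanoate | CCOC(=O)C[C@@H](O)c1ccccc1 | starting material
4 | ethyl (3S)-3-[3,5-bis(benzyloxy)-2-formylphenoxy]-3-phenylpropanoate | CCOC(=O)C[C@H](Oc1cc(OCc2ccccc2)cc(OCc2ccccc2)c1C=O)c1ccccc1 | intermediate
5 | (3S)-3-[3,5-bis(benzyloxy)-2-formylphenoxy]-3-phenylpropanoic acid | O=Cc1c(OCc2ccccc2)cc(OCc2ccccc2)cc1O[C@H](c1ccccc1)CC(=O)O | intermediate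
6 | tert-butyl 3-oxopentanoate | CCC(=O)CC(=O)OC(C)(C)C | starting material
7 | N-methoxy-N-methylpropanamide | CCC(=O)N(C)OC | starting material
8 | tert-butyl 4-methyl-3,5-dioxoheptanoate | CCC(=O)C(C)C(=O)CC(=O)OC(C)(C)C | intermediate
9 | (3S)-3-{3,5-bis(benzyloxy)-2-[2-(tert-butoxycarbonyl)-4-methyl-3,5-dioxohept-1-en-1-yl]phenoxy}-3-phenylpropanoic acid | CCC(=O)C(C)C(=O)C(=Cc1c(OCc2ccccc2)cc(OCc2ccccc2)cc1O[C@H](c1ccccc1)CC(=O)O)C(=O)OC(C)(C)C | intermediate
10 | (3S)-3-{3,5-bis(benzyloxy)-2-[2-(tert-butoxycarbonyl)-4-methyl-3,5-dioxoheptyl]phenoxy}-3-phenylpropanoic acid | CCC(=O)C(C)C(=O)C(Cc1c(OCc2ccccc2)cc(OCc2ccccc2)cc1O[C@H](c1ccccc1)CC(=O)O)C(=O)OC(C)(C)C | intermediate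
11 | tert-butyl 2-{[(2S)-5,7-bis(benzyloxy)-4-oxo-2-phenylchroman-8-yl]methyl}-4-methyl-3,5-dioxoheptanoate | CCC(=O)C(C)C(=O)C(Cc1c(OCc2ccccc2)cc(OCc2ccccc2)c2c1O[C@H](c1ccccc1)CC2=O)C(=O)OC(C)(C)C | intermediate
12 | 2-{[(2S)-5,7-bis(benzyloxy)-4-oxo-2-phenylchroman-8-yl]methyl}-4-methyl-3,5-dioxoheptanoic acid | CCC(=O)C(C)C(=O)C(Cc1c(OCc2ccccc2)cc(OCc2ccccc2)c2c1O[C@H](c1ccccc1)CC2=O)C(=O)O | intermediate
13 | (2S)-5,7-bis(benzyloxy)-8-[(6-ethyl-4-hydroxy-5-methyl-2-oxo-2H-pyran-3-yl)methyl]-2-phenylchroman-4-one | CCc1oc(=O)c(Cc2c(OCc3ccccc3)cc(OCc3ccccc3)c3c2O[C@H](c2ccccc2)CC3=O)c(O)c1C | intermediate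
14 | (2S)-8-[(6-ethyl-4-hydroxy-5-methyl-2-oxo-2H-pyran-3-yl)methyl]-5,7-dihydroxy-2-phenylchroman-4-one | CCc1oc(=O)c(Cc2c(O)cc(O)c3c2O[C@H](c2ccccc2)CC3=O)c(O)c1C | target

**Totals**
Total step count: 6. Longest linear sequence: 5 steps (1 → 2 → 5 → 10 → 13 → 14); step 3 is a one-step side branch.

**Steps most likely to fail, with fallbacks**

Step 4 is the least secure. The aldehyde is hindered and electron-rich, and an acyclic dioxo ester is a weaker partner than the cyclic CH-acids usually used. The arylidene 9 can also close by oxa-Michael addition to a dihydropyranone, or the proline iminium can be reduced instead. Fallback, setting out from 5 and coming back at 10: NaBH4 reduces the aldehyde to (3S)-3-[3,5-bis(benzyloxy)-2-(hydroxymethyl)phenoxy]-3-phenylpropanoic acid F2. Sc(OTf)3 (5 mol %) in CH2Cl2 then ionises this 2,4,6-trioxygenated benzylic alcohol, and the cation is trapped by the unhindered C2 enol of 8 (dehydrative SN1 benzylation of a 1,3-dicarbonyl), which gives 10 without passing through 9.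

Step 5 carries three risks: ring trifluoroacetylation, acid loss of the electron-rich benzyl unit from the dicarbonyl carbon, and partial loss of the 5-O-benzyl group (the last is harmless, since it converges in step 6). Fallback, setting out from 8 and 5 and coming back at 13: 8 alone is closed with TFA/TFAA to 6-ethyl-4-hydroxy-5-methyl-2H-pyran-2-one F3. F3 and 5 are joined by the proline/Hantzsch reductive alkylation, which is reliable for this strongly acidic cyclic partner, to give (3S)-3-{3,5-bis(benzyloxy)-2-[(6-ethyl-4-hydroxy-5-methyl-2-oxo-2H-pyran-3-yl)methyl]phenoxy}-3-phenylpropanoic acid F4. TFAA in CH2Cl2 at 0 °C then closes ring C alone and gives 13. This fallback forms the two rings in separate operations.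

Step 2 may give ethyl cinnamate by β-elimination of the activated β-hydroxy ester, or a lowered ee. Fallback, setting out from 2 and coming back at 4: the C–O bond is made first and the stereocentre afterwards. Phenol 2 is added to ethyl 3-phenylpropiolate (K2CO3, DMF, 60 °C, oxa-Michael addition) to give ethyl (2Z)-3-[3,5-bis(benzyloxy)-2-formylphenoxy]-3-phenylprop-2-enoate F1. F1 is reduced by asymmetric hydrogenation with a homogeneous Rh–bisphosphine or Ir–N,P catalyst (ligand screened, enantiomer chosen for S; benzyl ethers and the aldehyde are not touched) to ester 4, which is saponified as in step 2.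

**Further compounds**
F1 | step 2 | ethyl (2Z)-3-[3,5-bis(benzyloxy)-2-formylphenoxy]-3-phenylprop-2-enoate | CCOC(=O)/C=C(\Oc1cc(OCc2ccccc2)cc(OCc2ccccc2)c1C=O)c1ccccc1
F2 | step 4 | (3S)-3-[3,5-bis(benzyloxy)-2-(hydroxymethyl)phenoxy]-3-phenylpropanoic acid | OCc1c(OCc2ccccc2)cc(OCc2ccccc2)cc1O[C@H](c1ccccc1)CC(=O)O
F3 | step 5 | 6-ethyl-4-hydroxy-5-methyl-2H-pyran-2-one | CCc1oc(=O)cc(O)c1C
F4 | step 5 | (3S)-3-{3,5-bis(benzyloxy)-2-[(6-ethyl-4-hydroxy-5-methyl-2-oxo-2H-pyran-3-yl)methyl]phenoxy}-3-phenylpropanoic acid | CCc1oc(=O)c(Cc2c(OCc3ccccc3)cc(OCc3ccccc3)cc2O[C@H](c2ccccc2)CC(=O)O)c(O)c1C
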